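## Retrosynthetic overview

- **Feature:** C4 of the 1,5-diazocan-2-one ring is benzylic, bears the N-methyl nitrogen N5 and lies β to the lactam carbonyl C2. At the ketone oxidation level it is the aryl C=O of a benzoylacetamide whose amide nitrogen N1 already holds a 3-(methylamino)propyl arm.
- **Disconnection 1 (last forward step):** N5–C4, by ring-closing asymmetric reductive amination. This makes the only new ring (eight-membered) and the only stereocentre (4S) together, from an achiral open chain.
- **Disconnection 2:** amide N1–C2, from a secondary amine and ethyl benzoylacetate. The N-methyl nitrogen stays Boc-masked until just before ring closure and is then stored as its hydrochloride.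
- **Disconnection 3:** N1–C8, by reductive amination of N-Boc-N-methyl-3-aminopropanal (from 3-(methylamino)propan-1-ol) with N-(4-aminobutyl)benzamide.
- **Ring order:** both phenyl rings are bought and the diazocanone ring is closed last.

Key step: step 6

Assumption: the sense of induction of the spiro phosphoramidite on an eight-membered iminium ion cannot be derived from smaller rings, so (Ra,S,S)-SIPHOS-PE is written and its mirror image is used if a first analytical run shows hydride delivery to the Si face; N-(4-aminobutyl)benzamide is taken as a catalogue compound.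

## Route

Step 1
Reactants: 1 3-(methylamino)propan-1-ol
Product: 2 tert-butyl (3-hydroxypropyl)(methyl)carbamate
Conditions: Boc2O (1.05 equiv), CH2Cl2, 0 °C → rt
Reagents that add atoms: di-tert-butyl dicarbonate, CC(C)(C)OC(=O)OC(=O)OC(C)(C)C
Why: Carbamate (Boc) protection, in which the secondary amine is far more nucleophilic than the primary alcohol, so that without an acylation catalyst only nitrogen should react.

Step 2
Reactants: 2 tert-butyl (3-hydroxypropyl)(methyl)carbamate
Product: 3 tert-butyl methyl(3-oxopropyl)carbamate
Conditions: TEMPO (10 mol%), PhI(OAc)2 (1.1 equiv), CH2Cl2, rt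
Reagents that add atoms: none
Why: Oxoammonium (TEMPO/PhI(OAc)2) oxidation stops at the aldehyde in the absence of water and runs in a mildly acidic medium, which spares the Boc group and avoids base-induced β-elimination of the carbamate.

Step 3
Reactants: 3 tert-butyl methyl(3-oxopropyl)carbamate; 4 N-(4-aminobutyl)benzamide
Product: 6 tert-butyl {3-[(4-benzamidobutyl)amino]propyl}(methyl)carbamate, via aldimine 5 (not isolated)
Conditions: 4 (1.2 equiv), NaBH(OAc)3 (1.5 equiv), ClCH2CH2Cl, rt; aq NaHCO3
Reagents that add atoms: none
Why: Reductive amination with NaBH(OAc)3, in which the aldehyde condenses with the primary amine to aldimine 5, the imine is reduced faster than the aldehyde, the slight excess of 4 holds back a second alkylation, and the benzamide and Boc groups are inert.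

Step 4
Reactants: 6 tert-butyl {3-[(4-benzamidobutyl)amino]propyl}(methyl)carbamate; 7 ethyl benzoylacetate
Product: 8 tert-butyl {3-[(4-benzamidobutyl)(3-oxo-3-phenylpropanoyl)amino]propyl}(methyl)carbamate
Conditions: 7 (1.2 equiv), DMAP (30 mol%), toluene, reflux, EtOH distilled off
Reagents that add atoms: none
Why: DMAP-catalysed aminolysis of a β-keto ester, in which only the secondary amine of 6 is nucleophilic, removal of ethanol drives the acyl transfer, and the Boc group tolerates 110 °C in a neutral medium.

Step 5
Reactants: 8 tert-butyl {3-[(4-benzamidobutyl)(3-oxo-3-phenylpropanoyl)amino]propyl}(methyl)carbamate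
Product: 9 N-(4-benzamidobutyl)-N-[3-(methylamino)propyl]-3-oxo-3-phenylpropanamide hydrochloride
Conditions: HCl (4 M in dioxane, 10 equiv), CH2Cl2, 0 °C → rt; evaporation, trituration with Et2O
Reagents that add atoms: hydrogen chloride, Cl
Why: Acidolytic Boc cleavage leaves both amides and the β-keto amide intact, and isolation as the ammonium chloride ties up the nitrogen lone pair, so that neither self-condensation at the ketone nor N1-to-N5 acyl migration can start on storage.

Step 6
Reactants: 9 N-(4-benzamidobutyl)-N-[3-(methylamino)propyl]-3-oxo-3-phenylpropanamide hydrochloride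
Product: 13 N-{4-[(4S)-5-methyl-2-oxo-4-phenyl-1,5-diazocan-1-yl]butyl}benzamide (target), via free amino keto amide 10 (not isolated), via Z-enamino lactam 11 (not isolated), via iminium acetate 12 (not isolated)
Conditions: (i) NaOAc (1.0 equiv), 3 Å MS, THF–CF3CH2OH 9:1 (5 mM), 40 °C, 12 h, Ar; (ii) same vessel, [Ir(cod)Cl]2 (2.5 mol%), (Ra,S,S)-SIPHOS-PE (11 mol%) and I2 (10 mol%) premixed in THF, H2 (50 bar), 40 °C; aq Na2CO3
Reagents that add atoms: none
Why: Proposed new method: sodium acetate turns salt 9 into the amine/acetic acid pair 10, whose N-methyl nitrogen adds to the aryl ketone carbon (8-exo-trig) and loses water to the sieves, giving the ring-cis (Z) enamino lactam 11 in reversible equilibrium with its C3-protonated iminium acetate 12, and an iodide-modified Ir(III) hydride formed from H2 transfers hydride irreversibly to C4 of 12, which drains the unfavourable medium-ring equilibrium. The closest known reaction types are the Ir-catalysed direct asymmetric reductive amination of aryl ketones with secondary amines, the deprotection/intramolecular asymmetric reductive amination that closes five- to seven-membered rings, the I2-promoted Ir or Rh hydrogenation of cyclic N-alkyl α-aryl enamines and the reductive amination of β-keto amides in ammonium carboxylate buffers, none of which has closed an eight-membered ring or used a tertiary β-enamino lactam. The (4S) centre is set by the chiral phosphoramidite pocket, which has to deliver hydride to the Re face of C4 (N5 > phenyl > C3), and the ring helps because it allows only the ring-cis C=N+ geometry, so that a single iminium isomer meets the catalyst. Reduction of iminium rather than ketone rests on the catalyst type, which reduces C=N+ by an ionic outer-sphere path and is a poor ketone hydrogenation catalyst, on the ageing period before hydrogen is admitted, and on premixing I2 with iridium so that no free iodine reaches the enolisable C3. Ring closure rather than oligomerisation rests on the 5 mM dilution, on the tertiary amide N1, which should populate both rotamers about equally and so hold the aminopropyl arm syn to C3 part of the time, and on the planar N1–C2 unit, which removes transannular hydrogens. A titanium alkoxide is left out on purpose because it would bind the β-keto amide as a chelated enolate and blunt the ketone, and the acetic acid buffer at no more than 40 °C should keep the N1-to-N5 acyl shift through a six-membered tetrahedral intermediate slow.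

## Compound list

1 | 3-(methylamino)propan-1-ol | CNCCCO | starting material
2 | tert-butyl (3-hydroxypropyl)(methyl)carbamate | CN(CCCO)C(=O)OC(C)(C)C | intermediate
3 | tert-butyl methyl(3-oxopropyl)carbamate | CN(CCC=O)C(=O)OC(C)(C)C | intermediate
4 | N-(4-aminobutyl)benzamide | NCCCCNC(=O)c1ccccc1 | starting material
5 | tert-butyl {(3E)-3-[(4-benzamidobutyl)imino]propyl}(methyl)carbamate (not isolated) | CN(CC/C=N/CCCCNC(=O)c1ccccc1)C(=O)OC(C)(C)C | intermediate
6 | tert-butyl {3-[(4-benzamidobutyl)amino]propyl}(methyl)carbamate | CN(CCCNCCCCNC(=O)c1ccccc1)C(=O)OC(C)(C)C | intermediate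
7 | ethyl benzoylacetate (ethyl 3-oxo-3-phenylpropanoate) | CCOC(=O)CC(=O)c1ccccc1 | starting material
8 | tert-butyl {3-[(4-benzamidobutyl)(3-oxo-3-phenylpropanoyl)amino]propyl}(methyl)carbamate | CN(CCCN(CCCCNC(=O)c1ccccc1)C(=O)CC(=O)c1ccccc1)C(=O)OC(C)(C)C | intermediate
9 | N-(4-benzamidobutyl)-N-[3-(methylamino)propyl]-3-oxo-3-phenylpropanamide hydrochloride | CNCCCN(CCCCNC(=O)c1ccccc1)C(=O)CC(=O)c1ccccc1.Cl | intermediate
10 | N-(4-benzamidobutyl)-N-[3-(methylamino)propyl]-3-oxo-3-phenylpropanamide, free base (not isolated) | CNCCCN(CCCCNC(=O)c1ccccc1)C(=O)CC(=O)c1ccccc1 | intermediate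
11 | N-{4-[(3Z)-5-methyl-2-oxo-4-phenyl-5,6,7,8-tetrahydro-1,5-diazocin-1(2H)-yl]butyl}benzamide (not isolated) | CN1CCCN(CCCCNC(=O)c2ccccc2)C(=O)/C=C1/c1ccccc1 | intermediate
12 | 1-(4-benzamidobutyl)-5-methyl-2-oxo-4-phenyl-1,2,3,6,7,8-hexahydro-1,5-diazocin-5-ium acetate (not isolated) | C[N+]1=C(c2ccccc2)CC(=O)N(CCCCNC(=O)c2ccccc2)CCC1.CC(=O)[O-] | intermediate
13 | N-{4-[(4S)-5-methyl-2-oxo-4-phenyl-1,5-diazocan-1-yl]butyl}benzamide | CN1CCCN(CCCCNC(=O)c2ccccc2)C(=O)C[C@H]1c1ccccc1 | target

## Step count and risks

Total step count: 6. Longest linear sequence: 6 (1 → 2 → 3 → 6 → 8 → 9 → 13).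

**Step 6.**
- Four things may go wrong:
  - intermolecular condensation and cyclodimerisation may outrun the eight-membered closure;
  - the free ketone may be hydrogenated before the iminium ion forms;
  - facial selectivity at the flexible medium-ring iminium ion may be poor;
  - the acyl group may shift from N1 to N5 before closure.
- The fallback gives up the reductive amination, takes the stereocentre from a bought building block and uses known ring-expansion chemistry. It sets out from 4 and comes back at 13.
- (S)-4-Phenylazetidin-2-one F1, bought as the single enantiomer, is N-alkylated with 1-bromo-3-chloropropane (KOH, Bu4NHSO4, THF) to (S)-1-(3-chloropropyl)-4-phenylazetidin-2-one F2.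
- F2 alkylates an excess of amine 4 (NaI, K2CO3, MeCN, 60 °C) to N-[4-({3-[(4S)-2-oxo-4-phenylazetidin-1-yl]propyl}amino)butyl]benzamide F3.
- On heating in toluene the secondary amine of F3 attacks the strained lactam carbonyl through a six-membered tetrahedral intermediate, and the four-membered ring expands by four atoms. This is the transamidative ring expansion of N-(3-aminopropyl) β-lactams, and no bond at C4 is touched. It gives N-{4-[(4S)-2-oxo-4-phenyl-1,5-diazocan-1-yl]butyl}benzamide F4.
- Reductive methylation of N5 (aq HCHO, NaBH(OAc)3, ClCH2CH2Cl) then gives 13.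

**Step 4.**
- The secondary amine may condense at the ketone of the keto ester instead of attacking the ester. The aminolysis may also be slow enough that the Boc group is lost during a long reflux.
- The fallback replaces ester aminolysis by trapping of a preformed acylketene precursor. It sets out from 6 and comes back at 8.
- Meldrum's acid is C-acylated with benzoyl chloride (pyridine, CH2Cl2, 0 °C) to 5-[hydroxy(phenyl)methylidene]-2,2-dimethyl-1,3-dioxane-4,6-dione F5.
- F5 is warmed with 6 in toluene at 80–90 °C, where it fragments to benzoylketene. The amine captures benzoylketene irreversibly at the ketene carbon to give 8.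
- The ketone appears only after the amide bond exists, and the temperature is lower.

**Step 3.**
- The primary amine may be alkylated twice, and the β-carbamoyl aldehyde may lose its carbamate by β-elimination before it condenses.
- The fallback avoids the aldehyde altogether, which makes step 2 unnecessary. It sets out from 2 and 4 and comes back at 6.
- Amine 4 is sulfonylated with 2-nitrobenzenesulfonyl chloride (Et3N, CH2Cl2) to N-{4-[(2-nitrophenyl)sulfonylamino]butyl}benzamide F6.
- F6 is alkylated once, by design, with alcohol 2 under Fukuyama–Mitsunobu conditions (PPh3, DIAD, THF) to tert-butyl (3-{(4-benzamidobutyl)[(2-nitrophenyl)sulfonyl]amino}propyl)(methyl)carbamate F7.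
- Thiophenol/K2CO3 in DMF removes the sulfonyl group by ipso substitution to give 6.

## Further compounds

F1 | step 6 | (S)-4-phenylazetidin-2-one (bought) | O=C1C[C@H](N1)c2ccccc2
F2 | step 6 | (S)-1-(3-chloropropyl)-4-phenylazetidin-2-one | ClCCCN1C(=O)C[C@H]1c2ccccc2
F3 | step 6 | N-[4-({3-[(4S)-2-oxo-4-phenylazetidin-1-yl]propyl}amino)butyl]benzamide | O=C(NCCCCNCCCN1C(=O)C[C@H]1c2ccccc2)c3ccccc3
F4 | step 6 | N-{4-[(4S)-2-oxo-4-phenyl-1,5-diazocan-1-yl]butyl}benzamide | N1CCCN(CCCCNC(=O)c2ccccc2)C(=O)C[C@H]1c1ccccc1
F5 | step 4 | 5-[hydroxy(phenyl)methylidene]-2,2-dimethyl-1,3-dioxane-4,6-dione | CC1(C)OC(=O)C(=C(O)c2ccccc2)C(=O)O1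
F6 | step 3 | N-{4-[(2-nitrophenyl)sulfonylamino]butyl}benzamide | O=C(NCCCCNS(=O)(=O)c1ccccc1[N+](=O)[O-])c1ccccc1
F7 | step 3 | tert-butyl (3-{(4-benzamidobutyl)[(2-nitrophenyl)sulfonyl]amino}propyl)(methyl)carbamate | CN(CCCN(CCCCNC(=O)c1ccccc1)S(=O)(=O)c1ccccc1[N+](=O)[O-])C(=O)OC(C)(C)C
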